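**Numbering used throughout:** 1 keto ester (start); 2 (S)-carbinol; 3 bis-silyl ether (in flask); 4 phenol silyl ether; 5 aryl vinyl ether ester; 6 benzylic alcohol; 7 methallyl chloride (start); 8 diene; 9 benzodioxocine; 10 benzylic organolithium (in flask); 11 lithium alkoxide (in flask); 12 cis-hydroxy dihydrobenzofuran; 13 acetate; 14 allylic alcohol (in flask); 15 enal; 16 acid; 17 methyl ester; 18 free carbinol; 19 angelic acid (start); 20 mixed anhydride (in flask); 21 target.

## Analysis of the target

The target is a 2,3-dihydro-1-benzofuran (ring A benzene, ring B dihydrofuran; O1, C2, C3, C3a, C4–C7, C7a). It carries a methyl acrylate unit at C2 through its α-carbon (Cα), an acetoxy group at C3 and an (S)-1-(angeloyloxy)ethyl group at C5, para to O1. There are three stereocentres: C2 and C3 are both S with their substituents cis on ring B, and the (S) carbinol carbon of the side chain is too remote to control, or be controlled by, the ring centres. Every functional group is fragile. The C3 acetate is benzylic and anti to H2, so loss of acetic acid to the aromatic benzofuran is always downhill. The side-chain ester sits on a para-alkoxybenzylic carbon that ionises easily, the (Z)-2-methylbut-2-enoate isomerises to the E ester under nucleophilic or acidic catalysis, and the 2-substituted acrylate is a Michael acceptor. The difficulty is to obtain the cis-C2/C3 pair, which the common ring B closures do not favour, with absolute control and without late exposure to strong acid or base. The strategy rests on the fact that the C3 oxygen and the Cα arm stand cis on adjacent carbons of ring B. If the C3 oxygen is joined to the terminal methylene of the arm by an O–CH2 bond and the C2–C3 bond is opened, an eight-membered 1,5-benzodioxocine results, in which the future C2 (an aryl enol ether carbon) and the future C3 (a benzylic OCH2) face each other across the ring; re-forming C2–C3 is a [2,3]-sigmatropic shift whose bicyclic transition state can only give the cis product.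

## Retrosynthetic reasoning

**21 ⇒ 18 + 19.** The side-chain ester C–O bond is cut first. The Z-enoate isomerises easily and its alkene would interfere with any allylic oxidation, so it must arrive after all redox chemistry. Forward, a para-alkoxybenzylic secondary alcohol has to be acylated through mixed anhydride 20 without a nucleophilic catalyst and with retention at carbon.

**18 ⇒ 17.** The carbinol is masked as a silyl ether. This group survives hydride, organolithium, selenium and chlorite reagents and is removed by fluoride, which neither ionises the benzylic C–O bond nor touches the C3 acetate.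

**17 ⇒ 16 ⇒ 15 ⇒ 13 (through 14).** The ester carbon of the acrylate is traced back, one oxidation level at a time, to the methyl group of an isopropenyl substituent. No C–C bond is cut; the gain is that this carbon passes the strongly basic key step as an inert CH3. Forward, the allylic oxidation must choose the methyl group over the C2 methine, and 15 must be taken to acid and ester under buffered conditions.

**13 ⇒ 12.** The acetate is removed to expose the C3 hydroxyl, which is the group the key step delivers (as alkoxide 11).

**12 ⇒ 9 (through 11 and 10).** The C2–C3 bond is cut and the C3 oxygen is bonded to the terminal CH2 of the isopropenyl group. Cutting here, rather than at O1–C2 or C3–C3a, removes both ring stereocentres at once and leaves a precursor with no ring stereocentre. The cis relationship then becomes a consequence of geometry and only the absolute sense needs a reagent. Forward, C6 of 9 must be lithiated selectively, the C–C bond must form across the ring, and one of two mirror-image folding modes must be chosen.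

**9 ⇒ 8.** The C2=C3 double bond of the cyclic enol ether is opened to two terminal alkenes. A Z-trisubstituted aryl enol ether is hard to make selectively in open-chain form, whereas in an eight-membered ring only the Z isomer exists. Forward, a metathesis catalyst must close a medium ring from an aryl vinyl ether and a 1,1-disubstituted alkene.

**8 ⇒ 6 + 7; 6 ⇒ 5 ⇒ 4.** The allylic ether C–O bond is cut (alkoxide plus 7), the benzylic alcohol is traced to the ester of 5, and the vinyl–oxygen bond is cut to phenol 4. The vinyl group is introduced at the ester stage, so the copper reagent meets a single hydroxyl group and no salicyl alcohol that could chelate copper or esterify the boron reagent.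

**4 ⇒ 2 ⇒ 1 (through 3).** The silyl ether is removed and the carbinol stereocentre is traced to the ketone of 1. Having no neighbour that could direct it, this centre is set first, by catalyst control, on the cheapest compound of the route.

## Alternatives that were turned down

**Alternative 1: [2+2+2] benzannulation.** Ring A is disconnected into three alkynes: the tartrate-derived diyne A1 (a silyl ynol ether and a propargylic silyl ether linked through O1, C2 and C3) and the side-chain alkyne A2. Forward, Cp*RuCl(cod) would form a ruthenacycle from the two tethered alkynes (C3a–C7a) and insert A2 (C4–C5, C6–C7), giving A3 with rings A and B made together.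
- For: high convergence; C2 and C3 come from the chiral pool and the side-chain centre from a catalogue alkynol; the bulky silyl group should steer the side chain meta to it.
- Against: in A1 the ynol ether oxygen sits on the allylic carbon C2, so the substrate is an allyl alkynyl ether, a class prone to [3,3]-shift well below room temperature. Desymmetrising a tartrate into A1 is long. A3 still needs ipso-protodesilylation (acid next to two ionisable benzylic esters), a silyl-to-acetyl exchange, and oxidation of the isopropenyl methyl with the isomerisable Z-enoate already in place.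
- Comparison: it is stronger in convergence and in using only chiral-pool stereocentres. The chosen route offers robust ether-only intermediates up to the key step and keeps the Z-enoate out of every oxidation; it should also be about three to four steps shorter.

**Alternative 2: Friedel–Crafts closure of a chiral lactone acetal.** The C3a–C3 bond is cut, giving the aryloxy lactone acetal A4. Forward, BF3·OEt2 would ionise the acetal and the arene carbon ortho to oxygen would attack the oxocarbenium carbon to give tricyclic lactone A5.
- For: the two five-membered rings sharing C2–C3 can only be cis-fused, so the relative configuration is secured by well-understood chemistry. The acrylate carbon is already at the acid oxidation level and the auxiliary is cheap.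
- Against: the configuration drawn for A4 requires the (1S,2R,5S)-menthyl acetal, the mirror image of the cheap natural series. Installing the exocyclic methylene next to a β-aryloxy group invites E1cB loss of the phenoxide. The cation is an acyloxy-stabilised one attacked by a bromine-deactivated ring. A5 must then be opened to a hydroxy methyl ester in the presence of a reactive exocyclic enoate and against relactonisation, and the bromide must be converted to the carbinol side chain late, next to an acrylate.
- Comparison: it is stronger on certainty of the cis relationship and avoids the three-step oxidation of a methyl group. The chosen route delivers the open-chain C3 alcohol ready for acetylation, has the side-chain centre in place from step 1, and needs fewer steps.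

**Alternative 3: Palladium oxycarbonylation of an allenol.** The O1–C2 bond, the Cα–carbonyl bond and the lactone C–O bond are cut, giving allenyl carbinol A6. Forward, PdCl2 with CuCl2 under CO (divalent palladium) would make the phenol oxygen add to the proximal allene carbon, insert CO into the vinyl–palladium bond and let the C3 hydroxyl capture the acyl group, giving lactone A7.
- For: three bonds form in one operation by a known reaction type; only C3 has to be set beforehand; the acrylate oxidation level is reached directly. The overall count would probably be lower than here.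
- Against: A6 combines an ortho-hydroxybenzylic alcohol (prone to quinone methide formation) with an α-allenol, whose usual fate under divalent palladium is 5-endo cyclisation through the carbinol oxygen. The C2 configuration is fixed in the oxypalladation, before the lactone can select cis. A7 poses the same lactone-opening problem as A5, worsened by the ease of conjugate addition of methoxide.
- Comparison: it is stronger in step economy and in precedent for the key step. The chosen route offers a geometric guarantee for cis and an acyclic-ester end-game that never has to open a strained α-methylene lactone.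

Key step: step 7

**Assumptions.** The sense of induction of the tert-butyllithium–bis(oxazoline) complex on a cyclic substrate cannot be predicted with confidence. Both enantiomers of the ligand are made in the same way from the corresponding valinol; one calibration run settles the choice. Compounds 1, 7 and 19 are taken to be catalogue chemicals.

## Route

Step 1
Reactants: 1 methyl 5-acetyl-2-hydroxybenzoate
Product: 2 methyl 2-hydroxy-5-[(1S)-1-hydroxyethyl]benzoate
Conditions: RuCl(p-cymene)[(S,S)-TsDPEN] (1 mol%), HCO2H/Et3N (5:2), DMF, 40 °C
Reagents that add atoms: none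
Why: Noyori asymmetric transfer hydrogenation of an aryl methyl ketone; the (S,S) catalyst should deliver hydride to the Re face and give the (S) carbinol, as for other acetophenones. The acidic medium keeps the phenol protonated and the ester meta to the ketone offsets the donor effect of the para oxygen.

Step 2
Reactants: 2 methyl 2-hydroxy-5-[(1S)-1-hydroxyethyl]benzoate
Product: 4 methyl 5-[(1S)-1-{[tert-butyl(dimethyl)silyl]oxy}ethyl]-2-hydroxybenzoate, via bis-silyl ether 3 (not isolated)
Conditions: TBSCl (2.5 equiv), imidazole, DMF, rt; then MeOH, K2CO3, rt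
Reagents that add atoms: tert-butyldimethylsilyl chloride, CC(C)(C)[Si](C)(C)Cl
Why: Exhaustive silylation followed by methanolysis of the aryl silyl ether, which is far more labile than the secondary alkyl silyl ether because the salicylate phenoxide is a good leaving group. This avoids relying on kinetic discrimination between the two hydroxyl groups.

Step 3
Reactants: 4 methyl 5-[(1S)-1-{[tert-butyl(dimethyl)silyl]oxy}ethyl]-2-hydroxybenzoate
Product: 5 methyl 5-[(1S)-1-{[tert-butyl(dimethyl)silyl]oxy}ethyl]-2-(ethenyloxy)benzoate
Conditions: 2,4,6-trivinylcyclotriboroxane·pyridine (0.7 equiv), Cu(OAc)2 (1.0 equiv), pyridine, 4 Å MS, CH2Cl2, dry air, rt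
Reagents that add atoms: 2,4,6-trivinylcyclotriboroxane–pyridine complex, C=CB1OB(C=C)OB(C=C)O1.c1ccncc1
Why: Chan–Lam oxidative O-vinylation of a phenol with a vinylboronic acid equivalent. The phenol is the only free hydroxyl group, and the ester and silyl ether are inert to divalent copper and pyridine.

Step 4
Reactants: 5 methyl 5-[(1S)-1-{[tert-butyl(dimethyl)silyl]oxy}ethyl]-2-(ethenyloxy)benzoate
Product: 6 {5-[(1S)-1-{[tert-butyl(dimethyl)silyl]oxy}ethyl]-2-(ethenyloxy)phenyl}methanol
Conditions: LiAlH4, THF, 0 °C; Rochelle salt work-up, no acid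
Reagents that add atoms: none
Why: Hydride reduction of the aryl ester; the aryl vinyl ether and the silyl ether do not react with LiAlH4. Work-up and chromatography are kept basic because acid would add the new hydroxyl group to the neighbouring vinyl ether.

Step 5
Reactants: 6 {5-[(1S)-1-{[tert-butyl(dimethyl)silyl]oxy}ethyl]-2-(ethenyloxy)phenyl}methanol; 7 3-chloro-2-methylprop-1-ene
Product: 8 tert-butyl[(1S)-1-[4-(ethenyloxy)-3-{[(2-methylprop-2-en-1-yl)oxy]methyl}phenyl]ethoxy]dimethylsilane
Conditions: NaH, n-Bu4NI (cat.), THF/DMF, 0 °C to rt
Reagents that add atoms: none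
Why: Williamson ether synthesis of a primary benzylic alkoxide with an allylic chloride, assisted by iodide; all other groups are base-stable ethers.

Step 6
Reactants: 8 tert-butyl[(1S)-1-[4-(ethenyloxy)-3-{[(2-methylprop-2-en-1-yl)oxy]methyl}phenyl]ethoxy]dimethylsilane
Product: 9 (2Z)-8-[(1S)-1-{[tert-butyl(dimethyl)silyl]oxy}ethyl]-3-methyl-4H,6H-1,5-benzodioxocine
Conditions: second-generation Hoveyda–Grubbs catalyst RuCl2(H2IMes)(=CH-C6H4-2-OiPr) (5–10 mol%), 1,4-benzoquinone (10 mol%), toluene (0.005 M), 80 °C, argon sparge
Reagents that add atoms: none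
Why: Enol ether–olefin ring-closing metathesis with loss of ethene, a reaction type established for benzo-fused oxygen heterocycles from aryl vinyl ethers. The ring can only hold the Z trisubstituted enol ether, the arene and cis-alkene pre-organise the eight-membered closure, and benzoquinone suppresses ruthenium hydride isomerisation.

Step 7
Reactants: 9 (2Z)-8-[(1S)-1-{[tert-butyl(dimethyl)silyl]oxy}ethyl]-3-methyl-4H,6H-1,5-benzodioxocine
Product: 12 (2S,3S)-5-[(1S)-1-{[tert-butyl(dimethyl)silyl]oxy}ethyl]-2-(prop-1-en-2-yl)-2,3-dihydro-1-benzofuran-3-ol, via benzylic organolithium 10 (not isolated), via lithium alkoxide 11 (not isolated)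
Conditions: t-BuLi (1.5 equiv) premixed with C2-symmetric 3,3-bis(4-isopropyl-4,5-dihydrooxazol-2-yl)pentane (1.5 equiv, the enantiomer that leads to the (2S,3S) alcohol being chosen by trial), hexane, −78 °C; then H2O
Reagents that add atoms: tert-butyllithium, [Li]C(C)(C)C (lithium in 10 and 11 only; none of its atoms in 12)
Why: Proposed new method: the ligand-bound alkyllithium should remove one of the two diastereotopic benzylic protons at C6 of 9 (ring numbering O1 on the arene, C2H=C3(CH3), C4H2, O5, C6H2), the most acidic site, to give 10; the carbanion carbon then bonds to the enol ether carbon C2 across the ring while the allylic C4–O5 bond breaks and the double bond moves to C3=C4, a [2,3]-Wittig shift that gives 11 and, on quenching, 12. The closest known chemistry is [2,3]-Wittig ring contraction of macrocyclic diallylic and allyl propargyl ethers, together with enantioselective [2,3]-Wittig rearrangement of acyclic benzyl allyl ethers under alkyllithium and chiral bis(oxazoline) ligands; their combination in an eight-membered aryl enol ether is new. Ring B closes transannularly in a 5-exo-trig sense (C6 attacks C2 and the C2=C3 π bond lies outside the new ring), through an envelope of C6, O5, C4, C3 and C2 fused to the forming ring C6–C6a–C10a–O1–C2. Two five-membered arrays sharing the new bond can only be cis-fused, so the hydrogens at the two new centres end up cis and the C3 oxygen and the isopropenyl group lie on the same face of ring B; this relative configuration is set by ring geometry alone. The absolute sense (2S,3S) must come from the chiral lithium complex, which distinguishes the two mirror-image ring folds at the prochiral C6 methylene; the remote (S) centre cannot do this, but it turns any leakage into a diastereomer that can be separated. The step needs site selectivity for C6–H over the allylic C4–H, the vinylic C2–H and the side-chain benzylic C–H, and [2,3] over [1,2] migration; the first is secured by the doubly activated, unhindered C6 position and the absence of any carbonyl group, the second by low temperature and the fixed 1,5 relationship of C6 and C2. The driving force is the exchange of a carbanion for an alkoxide together with relief of medium-ring strain.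

Step 8
Reactants: 12 (2S,3S)-5-[(1S)-1-{[tert-butyl(dimethyl)silyl]oxy}ethyl]-2-(prop-1-en-2-yl)-2,3-dihydro-1-benzofuran-3-ol
Product: 13 (2S,3S)-5-[(1S)-1-{[tert-butyl(dimethyl)silyl]oxy}ethyl]-2-(prop-1-en-2-yl)-2,3-dihydro-1-benzofuran-3-yl acetate
Conditions: Ac2O, pyridine, DMAP (cat.), CH2Cl2, 0 °C
Reagents that add atoms: acetic anhydride, CC(=O)OC(C)=O
Why: O-acylation of a secondary alcohol with retention at C3. The mild base and low temperature avoid ionisation or elimination of the benzylic oxygen.

Step 9
Reactants: 13 (2S,3S)-5-[(1S)-1-{[tert-butyl(dimethyl)silyl]oxy}ethyl]-2-(prop-1-en-2-yl)-2,3-dihydro-1-benzofuran-3-yl acetate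
Product: 15 (2S,3S)-5-[(1S)-1-{[tert-butyl(dimethyl)silyl]oxy}ethyl]-2-(3-oxoprop-1-en-2-yl)-2,3-dihydro-1-benzofuran-3-yl acetate, via allylic alcohol 14 (not isolated)
Conditions: SeO2 (0.5 equiv), t-BuOOH (3 equiv), CH2Cl2, rt; filter; then MnO2, CH2Cl2, rt
Reagents that add atoms: selenium dioxide, O=[Se]=O (transfers the oxygen atom and is turned over by tert-butyl hydroperoxide, CC(C)(C)OO)
Why: Riley allylic oxidation by an ene reaction and [2,3]-shift; in 1,1-disubstituted alkenes the methyl group reacts in preference to a methine, so the CH3 and not C2–H should be oxidised. MnO2 then converts the alcohol–aldehyde mixture to the enal alone, being selective for allylic alcohols.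

Step 10
Reactants: 15 (2S,3S)-5-[(1S)-1-{[tert-butyl(dimethyl)silyl]oxy}ethyl]-2-(3-oxoprop-1-en-2-yl)-2,3-dihydro-1-benzofuran-3-yl acetate
Product: 16 2-[(2S,3S)-3-(acetyloxy)-5-[(1S)-1-{[tert-butyl(dimethyl)silyl]oxy}ethyl]-2,3-dihydro-1-benzofuran-2-yl]prop-2-enoic acid
Conditions: NaClO2, NaH2PO4, 2-methylbut-2-ene, t-BuOH/H2O, 0 °C to rt
Reagents that add atoms: sodium chlorite, [Na+].[O-]Cl=O (one oxygen atom)
Why: Pinnick oxidation, which takes α-substituted acroleins to acrylic acids without touching the alkene. The buffer protects the acetate and silyl ether, and the scavenger removes hypochlorous acid before it can chlorinate the arene.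

Step 11
Reactants: 16 2-[(2S,3S)-3-(acetyloxy)-5-[(1S)-1-{[tert-butyl(dimethyl)silyl]oxy}ethyl]-2,3-dihydro-1-benzofuran-2-yl]prop-2-enoic acid
Product: 17 methyl 2-[(2S,3S)-3-(acetyloxy)-5-[(1S)-1-{[tert-butyl(dimethyl)silyl]oxy}ethyl]-2,3-dihydro-1-benzofuran-2-yl]prop-2-enoate
Conditions: Me3SiCHN2, toluene/MeOH (4:1), 0 °C
Reagents that add atoms: trimethylsilyldiazomethane, C[Si](C)(C)C=[N+]=[N-] (its CH carbon becomes the ester methyl)
Why: Esterification of a carboxylic acid with a diazoalkane under neutral conditions. No base is present that could add to the acrylate or cleave the acetate.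

Step 12
Reactants: 17 methyl 2-[(2S,3S)-3-(acetyloxy)-5-[(1S)-1-{[tert-butyl(dimethyl)silyl]oxy}ethyl]-2,3-dihydro-1-benzofuran-2-yl]prop-2-enoate
Product: 18 methyl 2-[(2S,3S)-3-(acetyloxy)-5-[(1S)-1-hydroxyethyl]-2,3-dihydro-1-benzofuran-2-yl]prop-2-enoate
Conditions: HF·pyridine, pyridine, THF, 0 °C to rt
Reagents that add atoms: none
Why: Fluoride-mediated cleavage of the Si–O bond. The buffered, non-basic reagent attacks silicon, so the benzylic C–O bond is not ionised and the acetate neither migrates nor eliminates.

Step 13
Reactants: 18 methyl 2-[(2S,3S)-3-(acetyloxy)-5-[(1S)-1-hydroxyethyl]-2,3-dihydro-1-benzofuran-2-yl]prop-2-enoate; 19 (2Z)-2-methylbut-2-enoic acid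
Product: 21 methyl 2-[(2S,3S)-3-(acetyloxy)-5-[(1S)-1-{[(2Z)-2-methylbut-2-enoyl]oxy}ethyl]-2,3-dihydro-1-benzofuran-2-yl]prop-2-enoate, via mixed anhydride 20 (not isolated)
Conditions: 19, 2,4,6-trichlorobenzoyl chloride, Et3N, toluene, rt; then 18, toluene, 75 °C, no DMAP
Reagents that add atoms: 2,4,6-trichlorobenzoyl chloride, O=C(Cl)c1c(Cl)cc(Cl)cc1Cl (its acyl group is in intermediate 20 only; none of its atoms in 21)
Why: Yamaguchi-type esterification through the mixed anhydride, where the hindered trichlorobenzoyl carbonyl directs the alcohol to the angeloyl carbonyl. Leaving out the nucleophilic catalyst avoids the addition–elimination pathway that isomerises Z to E; the carbinol reacts at oxygen, so its configuration is retained.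

## Compound list

1 | methyl 5-acetyl-2-hydroxybenzoate | COC(=O)c1cc(C(C)=O)ccc1O | starting material
2 | methyl 2-hydroxy-5-[(1S)-1-hydroxyethyl]benzoate | COC(=O)c1cc([C@H](C)O)ccc1O | intermediate
3 | methyl 2-{[tert-butyl(dimethyl)silyl]oxy}-5-[(1S)-1-{[tert-butyl(dimethyl)silyl]oxy}ethyl]benzoate | COC(=O)c1cc([C@H](C)O[Si](C)(C)C(C)(C)C)ccc1O[Si](C)(C)C(C)(C)C | intermediate
4 | methyl 5-[(1S)-1-{[tert-butyl(dimethyl)silyl]oxy}ethyl]-2-hydroxybenzoate | COC(=O)c1cc([C@H](C)O[Si](C)(C)C(C)(C)C)ccc1O | intermediate
5 | methyl 5-[(1S)-1-{[tert-butyl(dimethyl)silyl]oxy}ethyl]-2-(ethenyloxy)benzoate | COC(=O)c1cc([C@H](C)O[Si](C)(C)C(C)(C)C)ccc1OC=C | intermediate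
6 | {5-[(1S)-1-{[tert-butyl(dimethyl)silyl]oxy}ethyl]-2-(ethenyloxy)phenyl}methanol | OCc1cc([C@H](C)O[Si](C)(C)C(C)(C)C)ccc1OC=C | intermediate
7 | 3-chloro-2-methylprop-1-ene (methallyl chloride) | C=C(C)CCl | starting material
8 | tert-butyl[(1S)-1-[4-(ethenyloxy)-3-{[(2-methylprop-2-en-1-yl)oxy]methyl}phenyl]ethoxy]dimethylsilane | C=COc1ccc([C@H](C)O[Si](C)(C)C(C)(C)C)cc1COCC(C)=C | intermediate
9 | (2Z)-8-[(1S)-1-{[tert-butyl(dimethyl)silyl]oxy}ethyl]-3-methyl-4H,6H-1,5-benzodioxocine | C/C1=C/Oc2ccc([C@H](C)O[Si](C)(C)C(C)(C)C)cc2COC1 | intermediate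
10 | 6-lithio derivative of 9 (benzylic α-oxy organolithium, ligand-bound) | C/C1=C/Oc2ccc([C@H](C)O[Si](C)(C)C(C)(C)C)cc2C([Li])OC1 | intermediate
11 | lithium (2S,3S)-5-[(1S)-1-{[tert-butyl(dimethyl)silyl]oxy}ethyl]-2-(prop-1-en-2-yl)-2,3-dihydro-1-benzofuran-3-olate | C=C(C)[C@@H]1Oc2ccc([C@H](C)O[Si](C)(C)C(C)(C)C)cc2[C@@H]1O[Li] | intermediate
12 | (2S,3S)-5-[(1S)-1-{[tert-butyl(dimethyl)silyl]oxy}ethyl]-2-(prop-1-en-2-yl)-2,3-dihydro-1-benzofuran-3-ol | C=C(C)[C@@H]1Oc2ccc([C@H](C)O[Si](C)(C)C(C)(C)C)cc2[C@@H]1O | intermediate
13 | (2S,3S)-5-[(1S)-1-{[tert-butyl(dimethyl)silyl]oxy}ethyl]-2-(prop-1-en-2-yl)-2,3-dihydro-1-benzofuran-3-yl acetate | C=C(C)[C@@H]1Oc2ccc([C@H](C)O[Si](C)(C)C(C)(C)C)cc2[C@@H]1OC(C)=O | intermediate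
14 | (2S,3S)-5-[(1S)-1-{[tert-butyl(dimethyl)silyl]oxy}ethyl]-2-(3-hydroxyprop-1-en-2-yl)-2,3-dihydro-1-benzofuran-3-yl acetate | C=C(CO)[C@@H]1Oc2ccc([C@H](C)O[Si](C)(C)C(C)(C)C)cc2[C@@H]1OC(C)=O | intermediate
15 | (2S,3S)-5-[(1S)-1-{[tert-butyl(dimethyl)silyl]oxy}ethyl]-2-(3-oxoprop-1-en-2-yl)-2,3-dihydro-1-benzofuran-3-yl acetate | C=C(C=O)[C@@H]1Oc2ccc([C@H](C)O[Si](C)(C)C(C)(C)C)cc2[C@@H]1OC(C)=O | intermediate
16 | 2-[(2S,3S)-3-(acetyloxy)-5-[(1S)-1-{[tert-butyl(dimethyl)silyl]oxy}ethyl]-2,3-dihydro-1-benzofuran-2-yl]prop-2-enoic acid | C=C(C(=O)O)[C@@H]1Oc2ccc([C@H](C)O[Si](C)(C)C(C)(C)C)cc2[C@@H]1OC(C)=O | intermediate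
17 | methyl 2-[(2S,3S)-3-(acetyloxy)-5-[(1S)-1-{[tert-butyl(dimethyl)silyl]oxy}ethyl]-2,3-dihydro-1-benzofuran-2-yl]prop-2-enoate | C=C(C(=O)OC)[C@@H]1Oc2ccc([C@H](C)O[Si](C)(C)C(C)(C)C)cc2[C@@H]1OC(C)=O | intermediate
18 | methyl 2-[(2S,3S)-3-(acetyloxy)-5-[(1S)-1-hydroxyethyl]-2,3-dihydro-1-benzofuran-2-yl]prop-2-enoate | C=C(C(=O)OC)[C@@H]1Oc2ccc([C@H](C)O)cc2[C@@H]1OC(C)=O | intermediate
19 | (2Z)-2-methylbut-2-enoic acid (angelic acid) | C/C=C(/C)C(=O)O | starting material
20 | (2Z)-2-methylbut-2-enoic 2,4,6-trichlorobenzoic anhydride | C/C=C(/C)C(=O)OC(=O)c1c(Cl)cc(Cl)cc1Cl | intermediate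
21 | methyl 2-[(2S,3S)-3-(acetyloxy)-5-[(1S)-1-{[(2Z)-2-methylbut-2-enoyl]oxy}ethyl]-2,3-dihydro-1-benzofuran-2-yl]prop-2-enoate | C=C(C(=O)OC)[C@@H]1Oc2ccc([C@H](C)OC(=O)/C(C)=C\C)cc2[C@@H]1OC(C)=O | target

## Step count and least certain steps

Total: 13 steps. Longest linear sequence: 13 steps, from 1 to 21; 7 and 19 enter as single catalogue reagents.

**Step 7 (key step, proposed new method).** Three things may go wrong.
- The carbanion may not reach C2 in the fold the shift requires (C4–O5 roughly perpendicular to the enol ether plane). It would then collapse by a radical-pair [1,2]-migration, or lithiation would drift to the vinylic C2–H or the side-chain benzylic C–H.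
- Facial discrimination by the ligand, developed on acyclic ethers, may be poor on a ring that interconverts between mirror-image folds; warming to force conversion would erode it further.
- The electron-rich enol ether terminus may be a sluggish acceptor.

Fallback, by known chemistry, from 4 to 13: the ring centres are set by catalyst-controlled ketone reduction. Ester 4 is treated with chloromethyllithium (ICH2Cl, MeLi·LiBr, THF, −78 °C) to give the chloromethyl ketone F1, which closes with K2CO3 in acetone to the benzofuran-3(2H)-one F2. Its lithium enolate (LDA, THF, −78 °C) is trapped with acetone to give the aldol adduct F3, whose C2 centre epimerises freely through the aromatic enol. Transfer hydrogenation with RuCl(p-cymene)[(R,R)-TsDPEN] in HCO2H/Et3N then acts as a dynamic kinetic resolution: hydride enters anti to the bulky C2 substituent of the faster-reacting epimer and should give the cis (2R,3S) diol F4 (the C2 descriptor differs from that of 12 only because of the tertiary hydroxyl). Acetylation of the secondary hydroxyl (Ac2O, pyridine) gives the hydroxy acetate F5, and dehydration of the tertiary alcohol towards a methyl group (SOCl2, pyridine, CH2Cl2, −20 °C) returns to the route at 13.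

**Step 6 (metathesis).** The catalyst is likely to load first on the vinyl ether and rest as a poorly reactive aryloxycarbene. This then has to engage a 1,1-disubstituted alkene in a medium-ring closure, so stalling, oligomerisation or alkene migration may win.

Fallback from 4 to 9: the enol ether C–O bond is made by copper catalysis. 4 is reduced (LiAlH4, THF) to the diol F6. Its disodium salt (NaH, 2.2 equiv, THF/DMF) is alkylated at the more nucleophilic benzylic alkoxide with the known reagent (Z)-3-bromo-1-iodo-2-methylprop-1-ene to give the (Z)-vinyl iodide F7. Intramolecular Ullmann-type O-vinylation (CuI, 1,10-phenanthroline, Cs2CO3, toluene, 110 °C, high dilution) then closes the ring with retention of alkene geometry and returns to the route at 9.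

**Step 13 (angeloylation).** Possible failures are isomerisation of the Z double bond to E if any nucleophile adds reversibly, thermal loss of acetic acid from C3 with aromatisation of ring B at 75 °C, and ionisation of the para-alkoxybenzylic carbinol.

Fallback from 18 to 21: the Z double bond is built on the molecule. 18 is esterified (DCC, DMAP, CH2Cl2, 0 °C) with 2-[bis(2,2,2-trifluoroethoxy)phosphoryl]propanoic acid to give the phosphonate ester F9. Still–Gennari olefination with acetaldehyde (KHMDS, 18-crown-6, THF, −78 °C) should give the Z-trisubstituted enoate, which is 21.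

**Step 9 (allylic oxidation).** Oxidation may be slow at the electron-poor end of the reactivity scale of 1,1-disubstituted alkenes. Longer exposure to selenious acid risks acid-promoted elimination of the C3 acetate or oxidation at C2–H.

Fallback from 13 to 15: ene-type allylic chlorination (PhSeCl cat., N-chlorosuccinimide, CH2Cl2, rt) gives the allylic chloride F8. Amine N-oxide oxidation (Me3NO, NaI cat., DMSO, rt) converts it to the enal, returning to the route at 15.

**Step 3 (O-vinylation).** The hydrogen-bonded, copper-chelating salicylate phenol may transmetalate slowly, so protodeboronation of the vinyl donor outruns coupling.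

Fallback from 4 to 5: iridium-catalysed transfer vinylation with vinyl acetate ([Ir(cod)Cl]2, Na2CO3, toluene, 100 °C). This proceeds by addition–elimination at iridium and makes no new intermediate.

## Further compounds

F1 | step 7 | 2-chloro-1-{5-[(1S)-1-{[tert-butyl(dimethyl)silyl]oxy}ethyl]-2-hydroxyphenyl}ethan-1-one | O=C(CCl)c1cc([C@H](C)O[Si](C)(C)C(C)(C)C)ccc1O
F2 | step 7 | 5-[(1S)-1-{[tert-butyl(dimethyl)silyl]oxy}ethyl]-1-benzofuran-3(2H)-one | O=C1COc2ccc([C@H](C)O[Si](C)(C)C(C)(C)C)cc21
F3 | step 7 | 5-[(1S)-1-{[tert-butyl(dimethyl)silyl]oxy}ethyl]-2-(2-hydroxypropan-2-yl)-1-benzofuran-3(2H)-one (C2 epimers, interconverting) | CC(C)(O)C1Oc2ccc([C@H](C)O[Si](C)(C)C(C)(C)C)cc2C1=O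
F4 | step 7 | (2R,3S)-5-[(1S)-1-{[tert-butyl(dimethyl)silyl]oxy}ethyl]-2-(2-hydroxypropan-2-yl)-2,3-dihydro-1-benzofuran-3-ol | CC(C)(O)[C@@H]1Oc2ccc([C@H](C)O[Si](C)(C)C(C)(C)C)cc2[C@@H]1O
F5 | step 7 | (2R,3S)-5-[(1S)-1-{[tert-butyl(dimethyl)silyl]oxy}ethyl]-2-(2-hydroxypropan-2-yl)-2,3-dihydro-1-benzofuran-3-yl acetate | CC(C)(O)[C@@H]1Oc2ccc([C@H](C)O[Si](C)(C)C(C)(C)C)cc2[C@@H]1OC(C)=O
F6 | step 6 | 4-[(1S)-1-{[tert-butyl(dimethyl)silyl]oxy}ethyl]-2-(hydroxymethyl)phenol | OCc1cc([C@H](C)O[Si](C)(C)C(C)(C)C)ccc1O
F7 | step 6 | 4-[(1S)-1-{[tert-butyl(dimethyl)silyl]oxy}ethyl]-2-({[(2Z)-3-iodo-2-methylprop-2-en-1-yl]oxy}methyl)phenol | C/C(=C/I)COCc1cc([C@H](C)O[Si](C)(C)C(C)(C)C)ccc1O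
F8 | step 9 | (2S,3S)-5-[(1S)-1-{[tert-butyl(dimethyl)silyl]oxy}ethyl]-2-(3-chloroprop-1-en-2-yl)-2,3-dihydro-1-benzofuran-3-yl acetate | C=C(CCl)[C@@H]1Oc2ccc([C@H](C)O[Si](C)(C)C(C)(C)C)cc2[C@@H]1OC(C)=O
F9 | step 13 | methyl 2-[(2S,3S)-3-(acetyloxy)-5-[(1S)-1-({2-[bis(2,2,2-trifluoroethoxy)phosphoryl]propanoyl}oxy)ethyl]-2,3-dihydro-1-benzofuran-2-yl]prop-2-enoate (mixture at the phosphonate carbon) | C=C(C(=O)OC)[C@@H]1Oc2ccc([C@H](C)OC(=O)C(C)P(=O)(OCC(F)(F)F)OCC(F)(F)F)cc2[C@@H]1OC(C)=O
F0 | step 3 | none | none
A1 | alternative 1 | tert-butyl{[(3S,4S)-5-methyl-4-{[(trimethylsilyl)ethynyl]oxy}hex-5-en-1-yn-3-yl]oxy}dimethylsilane | C=C(C)[C@H](OC#C[Si](C)(C)C)[C@@H](O[Si](C)(C)C(C)(C)C)C#C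
A2 | alternative 1 | (2S)-but-3-yn-2-yl (2Z)-2-methylbut-2-enoate | C#C[C@H](C)OC(=O)/C(C)=C\C
A3 | alternative 1 | (1S)-1-[(2S,3S)-3-{[tert-butyl(dimethyl)silyl]oxy}-2-(prop-1-en-2-yl)-7-(trimethylsilyl)-2,3-dihydro-1-benzofuran-5-yl]ethyl (2Z)-2-methylbut-2-enoate | C=C(C)[C@@H]1Oc2c([Si](C)(C)C)cc([C@H](C)OC(=O)/C(C)=C\C)cc2[C@@H]1O[Si](C)(C)C(C)(C)C
A4 | alternative 2 | (4S,5S)-4-(4-bromophenoxy)-3-methylidene-5-{[(1S,2R,5S)-5-methyl-2-(propan-2-yl)cyclohexyl]oxy}oxolan-2-one | CC(C)[C@H]1CC[C@H](C)C[C@@H]1O[C@H]2OC(=O)C(=C)[C@@H]2Oc3ccc(Br)cc3
A5 | alternative 2 | (3aS,8bS)-7-bromo-3-methylidene-3a,8b-dihydrofuro[3,2-b][1]benzofuran-2(3H)-one (cis-fused) | C=C1[C@@H]2Oc3ccc(Br)cc3[C@@H]2OC1=O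
A6 | alternative 3 | 4-[(1S)-1-{[tert-butyl(dimethyl)silyl]oxy}ethyl]-2-[(1R)-1-hydroxybuta-2,3-dien-1-yl]phenol | C=C=C[C@@H](O)c1cc([C@H](C)O[Si](C)(C)C(C)(C)C)ccc1O
A7 | alternative 3 | (3aS,8bS)-7-[(1S)-1-{[tert-butyl(dimethyl)silyl]oxy}ethyl]-3-methylidene-3a,8b-dihydrofuro[3,2-b][1]benzofuran-2(3H)-one (cis-fused) | C=C1[C@@H]2Oc3ccc([C@H](C)O[Si](C)(C)C(C)(C)C)cc3[C@@H]2OC1=O
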